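Leave summer and dusk closed, stirred and at temperature for their 20 d.

| flask | E | temperature | remark | time |
|---|---|---|---|---|
| north | 0.073 M | 85 °C | run made earlier |  |
| north-west | 0.12 M | 98 °C | run made earlier |  |
| summer | 0.10 M | 90 °C |  | 20 d |
| dusk | 0.060 M | 105 °C |  | 20 d |

| run | time / d | J / % | E / % |
|---|---|---|---|
| north | 2.50 | 33.0 | 6.7 |
| north | 5.00 | 54.7 | 4.3 |
| north | 8.00 | 70.8 | 1.2 |
| north | 10.0 | 77.2 | 1.3 |
| north | 12.0 | 82.1 | 1.1 |
| north | 15.0 | 87.3 | 0 |
| north-west | 1.04 | 46.7 | 7.1 |
| north-west | 1.67 | 63.5 | 3.2 |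
| north-west | 3.00 | 79.8 | 1.1 |
| north-west | 5.00 | 87.7 | 0.2 |
| north-west | 8.00 | 89.1 | 0.4 |
| north-west | 15.0 | 89.3 | 0.1 |

(each reading ± 0.5 percentage points)



* the flask that ends with the higher amount of J, in percent of the E charged, or "neither" when 2 percentage points or less lies between them (summer / dusk / neither)
* final J, as a percentage of the E charged, in summer
* final J, as a percentage of the E charged, in dusk

In the north run at 2.50 d, the readings of J and E together come to 39.7% of the charge, so 60.3% sits in forms we do not read. We treat the gap to final J as closing first-order, as exp(−kt), with k its rate constant. Equal time steps give k with no ceiling assumed: north gives 0.160 /d. North-west, levelling at 89.3%, gives 0.766 /d. Interpolating ln k in temperature gives 0.292 /d at 90 °C for summer: this is the clearing constant, the first-order rate at which the gap to final J closes. Dusk, extrapolated, clears faster, at 1.78 /d. Over 20 d we reckon that the constant leaves 0.289% of the gap in summer, hardly any, so we expect side losses rather than time to hold final J below the charge; the two runs changed temperature and the amount of E together.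

The forecast gives 92% (90% to 94%) for summer, 91% (85% to 96%) for dusk, and neither, adding that “dusk is genuinely ambiguous”.

    E ⇌ Q (K = 4.76, k = 0.0123 /min, Ea = 120 kJ/mol, ΔH = −58.0 kJ/mol)
    Q → G (k = 3.52 × 10⁻⁴ /min, Ea = 128 kJ/mol)
    G ⇌ L (K = 2.37, k = 8.95 × 10⁻⁴ /min, Ea = 115 kJ/mol, ΔH = −55.0 kJ/mol)
    Q ⇌ Z (K = 0.240, k = 1.72 × 10⁻⁴ /min, Ea = 119 kJ/mol, ΔH = 22.0 kJ/mol)
    G → J (k = 0.00557 /min, Ea = 115 kJ/mol)
    2 E → D (k = 0.00429 /M/min, Ea = 96.0 kJ/mol)
    E → X (k = 1.67 × 10⁻⁶ /min, Ea = 127 kJ/mol)
    (constants at 90 °C)

The answer is neither: summer ends with J at 92.6% and dusk at 92.8%, 0.24 percentage points apart. D holds 7.16% of the charge in summer and 7.00% in dusk. Summer's E, Q, G, L and Z total 0.172% at the end, against 0.268% reckoned from the clearing constant. For a flask like summer kept at 65 °C, that constant, extrapolated, comes to 0.0144 /d, and summer's final J of 92.6%, taken as the ceiling over the same 20 d, gives 23.2%; that flask ends with J at 23.2%.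

The data were computed for substances that don't exist.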